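The route rests on disconnecting both C–O bonds of the vicinal diol formed by the ring carbon C5 (tertiary carbinol) and the side-chain carbon C1' (secondary carbinol), which sit next to the acetoxy-bearing C4 of the cyclopentenone ring. A single syn-dihydroxylation of an exocyclic C5=C1' alkene installs both hydroxyls and both stereocentres, the C4 acetate steering the oxidant to the opposite ring face and the E geometry fixing C1'. The precursor is therefore the flat cross-conjugated dienone (R,E)-4-acetoxy-5-pentadecylidenecyclopent-2-en-1-one, assembled by aldol condensation of an enantiopure 4-silyloxycyclopentenone with pentadecanal and a silyl-to-acetyl exchange.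

Key step: step 5

Assumption: silyl ether 1 is bought as the S enantiomer; target ring numbering (C1 carbonyl, C2=C3, C4 oxygen-bearing carbon, C5, side-chain C1') is used for all compounds, and the change of the C4 descriptor from S in 1 to R from 4 onward is a CIP priority change (C5 outranks C3 once it is substituted), not an inversion.

Step 1
Reactants: 1 (S)-4-(tert-butyldimethylsilyloxy)cyclopent-2-en-1-one; 2 pentadecanal
Product: 4 (4R,5S)-4-(tert-butyldimethylsilyloxy)-5-(1-hydroxypentadecyl)cyclopent-2-en-1-one (4,5-trans; both C1' epimers), via lithium dienolate 3 (not isolated)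
Conditions: LiN(i-Pr)2 (1.1 equiv), THF, −78 °C; 2, −78 °C; aq. NH4Cl at −78 °C
Reagents that add atoms: none
Why: Kinetic deprotonation at C5 gives the cross-conjugated lithium dienolate 3, whose directed aldol addition to the aldehyde should occur on the ring face opposite the C4 silyloxy group (C5 trans to it), the C1' epimer mixture being irrelevant because C5–H and C1'–OH are both lost in step 2, while the low temperature holds back β-elimination of silanolate.

Step 2
Reactants: 4 (4R,5S)-4-(tert-butyldimethylsilyloxy)-5-(1-hydroxypentadecyl)cyclopent-2-en-1-one
Product: 6 (R,E)-4-(tert-butyldimethylsilyloxy)-5-pentadecylidenecyclopent-2-en-1-one, via C1' methanesulfonate 5 (not isolated)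
Conditions: MsCl, Et3N, DMAP (cat.), CH2Cl2, −20 °C to rt
Reagents that add atoms: none
Why: Mesylation of the secondary alcohol followed by amine-induced E1cB elimination through the acidic C5–H completes the aldol condensation and should favour the thermodynamically preferred E-alkylidene (chain away from the carbonyl oxygen), any Z isomer being removed by chromatography and C4 not taking part.

Step 3
Reactants: 6 (R,E)-4-(tert-butyldimethylsilyloxy)-5-pentadecylidenecyclopent-2-en-1-one
Product: 7 (R,E)-4-hydroxy-5-pentadecylidenecyclopent-2-en-1-one
Conditions: 48% aq. HF, MeCN, 0 °C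
Reagents that add atoms: none
Why: Silyl ether cleavage by HF under acidic, weakly nucleophilic conditions should free the C4 alcohol without the basicity of fluoride salts, and ionisation at C4 is disfavoured because both flanking alkenes are acyl-substituted and electron-poor.

Step 4
Reactants: 7 (R,E)-4-hydroxy-5-pentadecylidenecyclopent-2-en-1-one
Product: 8 (R,E)-4-acetoxy-5-pentadecylidenecyclopent-2-en-1-one
Conditions: Ac2O, pyridine, DMAP (cat.), CH2Cl2, 0 °C
Reagents that add atoms: acetic anhydride, CC(=O)OC(C)=O
Why: DMAP-catalysed O-acylation of the secondary allylic alcohol should be fast at low temperature, C5 carries no hydrogen that would allow β-elimination of the new acetate, and the C4 configuration is untouched.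

Step 5
Reactants: 8 (R,E)-4-acetoxy-5-pentadecylidenecyclopent-2-en-1-one
Product: 10 (4R,5S)-4-acetoxy-5-hydroxy-5-[(S)-1-hydroxypentadecyl]cyclopent-2-en-1-one, via cyclic osmate ester 9 (not isolated)
Conditions: OsO4 (5 mol %), NMO (1.05 equiv), citric acid (1 equiv), THF/t-BuOH/H2O, 0 °C to rt; aq. Na2SO3
Reagents that add atoms: osmium tetroxide, O=[Os](=O)(=O)=O; N-methylmorpholine N-oxide, C[N+]1([O-])CCOCC1; water, O
Why: OsO4 adds suprafacially across C5=C1' in a concerted [3+2] cycloaddition to give the hexavalent osmium glycolate 9, which NMO reoxidises and water hydrolyses, so both C–O bonds are made on one face in one event. The closest known reaction type is the catalytic OsO4/NMO syn-dihydroxylation of alkylidene cycloalkanones and of cyclic allylic esters anti to the oxygen substituent. No ring of the product is closed; only the transient five-membered osmate ring forms, by cycloaddition. C5 is controlled by the C4 acetate, which blocks its own face so that the new C5–OH ends up trans to it (5S), and C1' is fixed by the E geometry, which places the chain on the C4 side and translates stereospecifically into 1'S. The step needs chemoselectivity for the exocyclic alkene over the C2=C3 enone alkene and face selectivity; the first should follow from the higher substitution and electron density of the trisubstituted alkene toward the electrophilic oxidant, helped by a limiting charge of NMO and low temperature, the second from the adjacent acetate. Citric acid keeps the medium acidic, which speeds osmate hydrolysis for this electron-poor alkene and suppresses acetyl migration and retro-aldol cleavage of the product.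

Compound list
1 | (S)-4-(tert-butyldimethylsilyloxy)cyclopent-2-en-1-one | O=C1C=C[C@@H](O[Si](C)(C)C(C)(C)C)C1 | starting material
2 | pentadecanal | CCCCCCCCCCCCCCC=O | starting material
3 | lithium cross-conjugated dienolate of 1 (C4 unchanged) | [Li]OC1=C[C@H](O[Si](C)(C)C(C)(C)C)C=C1 | intermediate (not isolated)
4 | (4R,5S)-4-(tert-butyldimethylsilyloxy)-5-(1-hydroxypentadecyl)cyclopent-2-en-1-one, 4,5-trans, both C1' epimers | CCCCCCCCCCCCCCC(O)[C@@H]1C(=O)C=C[C@H]1O[Si](C)(C)C(C)(C)C | intermediate
5 | C1' methanesulfonate of 4 | CCCCCCCCCCCCCCC(OS(C)(=O)=O)[C@@H]1C(=O)C=C[C@H]1O[Si](C)(C)C(C)(C)C | intermediate (not isolated)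
6 | (R,E)-4-(tert-butyldimethylsilyloxy)-5-pentadecylidenecyclopent-2-en-1-one | CCCCCCCCCCCCCC/C=C1/C(=O)C=C[C@H]1O[Si](C)(C)C(C)(C)C | intermediate
7 | (R,E)-4-hydroxy-5-pentadecylidenecyclopent-2-en-1-one | CCCCCCCCCCCCCC/C=C1/C(=O)C=C[C@H]1O | intermediate
8 | (R,E)-4-acetoxy-5-pentadecylidenecyclopent-2-en-1-one (key-step precursor) | CCCCCCCCCCCCCC/C=C1/C(=O)C=C[C@H]1OC(C)=O | intermediate
9 | cyclic hexavalent osmium glycolate bridging the C5 and C1' oxygens | CCCCCCCCCCCCCC[C@@H]1O[Os](=O)(=O)O[C@@]12C(=O)C=C[C@H]2OC(C)=O | intermediate (not isolated)
10 | (4R,5S)-4-acetoxy-5-hydroxy-5-[(S)-1-hydroxypentadecyl]cyclopent-2-en-1-one | CCCCCCCCCCCCCC[C@H](O)[C@@]1(O)C(=O)C=C[C@H]1OC(C)=O | target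

Total step count: 5. Longest linear sequence: 5 steps (1 → 4 → 6 → 7 → 8 → 10).

Steps most likely to fail

Step 5. The oxidant may also attack the ring C2=C3 enone alkene, either in competition with the exocyclic alkene or after it (over-oxidation); incomplete face discrimination is the lesser concern. The fallback sets out from 8 and comes back at 10, and masks the ring alkene before oxidation. Thiophenol with catalytic Et3N (CH2Cl2, −40 °C) should add in conjugate fashion to the less hindered ring β-carbon C3, anti to the acetate, to give (3S,4S,E)-4-acetoxy-5-pentadecylidene-3-(phenylthio)cyclopentan-1-one F1. Stoichiometric OsO4 with pyridine (THF, −40 °C; aq. NaHSO3), which leaves thioethers untouched in the absence of a co-oxidant, should then dihydroxylate the only remaining alkene anti to the acetate to give (3S,4S,5S)-4-acetoxy-5-hydroxy-5-[(S)-1-hydroxypentadecyl]-3-(phenylthio)cyclopentan-1-one F2. Oxidation with mCPBA (1 equiv, CH2Cl2, −78 °C) gives the corresponding sulfoxide F3, which on warming should lose benzenesulfenic acid by syn-elimination toward the acidic C2–H and restore the C2=C3 enone of 10.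

Step 1. The β-silyloxy dienolate may fragment with loss of silanolate, or be quenched by proton transfer from the enolisable aldehyde, before the C–C bond forms. The fallback sets out from 2 and comes back at 8, and builds the C5=C1' bond without any ketone enolate. Pyrrolidine-mediated condensation of 2 with freshly cracked cyclopentadiene (MeOH, rt) gives 6-tetradecylfulvene F4. Sensitised photooxygenation (O2, tetraphenylporphyrin, hν, CH2Cl2, −78 °C) gives 7-pentadecylidene-2,3-dioxabicyclo[2.2.1]hept-5-ene F5. Et3N added at −78 °C should trigger a Kornblum–DeLaMare rearrangement by removing the bridgehead hydrogen remote from the chain, which puts the chain on the carbinol side and gives racemic (E)-4-hydroxy-5-pentadecylidenecyclopent-2-en-1-one F6. Lipase-catalysed kinetic resolution (Burkholderia cepacia lipase, vinyl acetate, t-BuOMe, rt) then acetylates one enantiomer; the empirical size rule for secondary alcohols, with the alkylidene-bearing C5 side as the large group, predicts this to be the R alcohol, giving 8 directly.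

Step 2. Reversible deprotonation at the doubly allylic C4 under the amine base may erode the enantiomeric purity during the elimination. The fallback sets out from 7 and comes back at 8: the chemical acetylation of step 4 is replaced by a lipase-catalysed transesterification with vinyl acetate (Burkholderia cepacia lipase or Candida antarctica lipase B, t-BuOMe, rt). This is a kinetic resolution in which the same size rule predicts faster acylation of the R alcohol, so the minor S enantiomer should stay behind as alcohol and 8 should be obtained enantiomerically upgraded.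

Further compounds
F1 | step 5 | (3S,4S,E)-4-acetoxy-5-pentadecylidene-3-(phenylthio)cyclopentan-1-one | CCCCCCCCCCCCCC/C=C1/C(=O)C[C@H](Sc2ccccc2)[C@H]1OC(C)=O
F2 | step 5 | (3S,4S,5S)-4-acetoxy-5-hydroxy-5-[(S)-1-hydroxypentadecyl]-3-(phenylthio)cyclopentan-1-one | CCCCCCCCCCCCCC[C@H](O)[C@@]1(O)C(=O)C[C@H](Sc2ccccc2)[C@H]1OC(C)=O
F3 | step 5 | (3S,4S,5S)-4-acetoxy-5-hydroxy-5-[(S)-1-hydroxypentadecyl]-3-(phenylsulfinyl)cyclopentan-1-one, both sulfur epimers | CCCCCCCCCCCCCC[C@H](O)[C@@]1(O)C(=O)C[C@H](S(=O)c2ccccc2)[C@H]1OC(C)=O
F4 | step 1 | 6-tetradecylfulvene | CCCCCCCCCCCCCCC=C1C=CC=C1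
F5 | step 1 | 7-pentadecylidene-2,3-dioxabicyclo[2.2.1]hept-5-ene (racemic) | CCCCCCCCCCCCCCC=C1C2C=CC1OO2
F6 | step 1 | racemic (E)-4-hydroxy-5-pentadecylidenecyclopent-2-en-1-one | CCCCCCCCCCCCCC/C=C1/C(=O)C=CC1O
F0 | step 2 | none | none
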